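**Plan**
1. Locants: piperidine N1, C2 (CH3), C3 (OH), C4, C5, C6. The side chain runs C1′–C16′ from the ring, with OH at C4′ and C15′.
2. Retrosynthetic cuts: (i) three O–benzyl bonds and a C1′≡C2′ unsaturation. (ii) C6–H. (iii) In one event C6–C1′ and N1–C2, with a C2–C6 bond restored, which gives a terminal alkyne and a cyclopentanone oxime mesylate. (iv) C2′–C3′ (acetylide + epoxide) and C13′–C14′ (Grignard + propylene oxide).
3. Enabling feature: N1 lies between the methyl-bearing C2 and the chain-bearing C6. Removing N1 from the six-membered ring leaves the carbocycle C2–C3–C4–C5–C6. This is a trans-3-benzyloxy-2-methylcyclopentanone with C6 as carbonyl carbon, and in its (E)-oxime mesylate the C2–C6 bond is antiperiplanar to N–O.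
4. Forward order: ring fragment (steps 1–6) and chain (steps 7–12) are made separately. Step 13 expands the five-membered ring to the piperidine, joins the fragments and reduces the imine in one flask. Step 14 saturates and debenzylates.
5. Stereochemistry: C3 from a CBS reduction. C2 by thermodynamic epimerisation (trans to C3–O), carried through the 1,2-shift with retention. C6 by axial hydride delivery (all-equatorial ring). C15′ from (S)-propylene oxide. C4′ from hydrolytic kinetic resolution.

Key step: step 13

Assumption: the sense of induction follows the accepted models, in which the α-methylvinyl flank of the enone is the large group for the (R)-CBS catalyst and the (S,S)-(salen)Co catalyst hydrolyses the (R)-alkyloxirane.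

**Step 1**
Reactants: 1 2-methylcyclopent-2-en-1-one
Product: 2 (1S)-2-methylcyclopent-2-en-1-ol
Conditions: (R)-Me-CBS (10 mol %), BH3·SMe2, THF, −20 °C; MeOH
Reagents that add atoms: none
Why: Corey–Bakshi–Shibata reduction: the oxazaborolidine–borane complex binds the carbonyl oxygen anti to the bulkier α-methylvinyl flank and delivers hydride 1,2 to one face only, which should set the carbinol carbon (the later C3) as S.

**Step 2**
Reactants: 2 (1S)-2-methylcyclopent-2-en-1-ol
Product: 3 ({[(1S)-2-methylcyclopent-2-en-1-yl]oxy}methyl)benzene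
Conditions: NaH, BnBr, TBAI (cat.), THF, 0 °C → rt
Reagents that add atoms: benzyl bromide, BrCc1ccccc1
Why: Williamson ether synthesis on the sodium alkoxide; the C–O bond of the stereocentre is not touched, and benzyl is chosen because it survives boranes, alanes and base and leaves in the last hydrogenation.

**Step 3**
Reactants: 3 ({[(1S)-2-methylcyclopent-2-en-1-yl]oxy}methyl)benzene
Product: 5 (1S,2R,3S)-3-(benzyloxy)-2-methylcyclopentan-1-ol, via B-alkyl-9-BBN 4 (not isolated)
Conditions: 9-BBN, THF, reflux; NaOH, H2O2, 0 °C → rt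
Reagents that add atoms: hydrogen peroxide, OO
Why: Brown hydroboration–oxidation: boron adds to the unsubstituted alkene carbon, H and B add syn from the face anti to OBn and C–B is oxidised with retention; the new carbinol centre is erased and the methyl-bearing centre re-equilibrated in step 4, so that only the regiochemistry is critical.

**Step 4**
Reactants: 5 (1S,2R,3S)-3-(benzyloxy)-2-methylcyclopentan-1-ol
Product: 7 (2R,3S)-3-(benzyloxy)-2-methylcyclopentan-1-one, via cis-ketone 6 (not isolated)
Conditions: TPAP (5 mol %), NMO, 4 Å MS, CH2Cl2, rt; filtration; DBU (0.1 equiv), CH2Cl2, rt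
Reagents that add atoms: none
Why: Ley–Griffith oxidation gives the cis-ketone, and base-catalysed epimerisation through the enolate (a thermodynamically controlled, stereoconvergent event) should funnel every C2 epimer into the less strained trans-2,3-disubstituted cyclopentanone, reprotonation of the enolate being faster than expulsion of the poor leaving group benzyloxide.

**Step 5**
Reactants: 7 (2R,3S)-3-(benzyloxy)-2-methylcyclopentan-1-one
Product: 8 (1E,2S,3S)-3-(benzyloxy)-2-methylcyclopentan-1-one oxime
Conditions: NH2OH·HCl, NaOAc, MeOH, rt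
Reagents that add atoms: hydroxylamine hydrochloride, Cl.NO
Why: Oxime condensation: allylic-type strain between N–OH and the 2-methyl group should make the E isomer (OH anti to the branched α-carbon) dominant, and the buffered medium leaves the thermodynamically preferred trans arrangement unchanged (the C2 descriptor changes only because of CIP ranking).

**Step 6**
Reactants: 8 (1E,2S,3S)-3-(benzyloxy)-2-methylcyclopentan-1-one oxime
Product: 9 (1E,2S,3S)-3-(benzyloxy)-2-methylcyclopentan-1-one O-(methylsulfonyl)oxime
Conditions: MsCl, Et3N, CH2Cl2, −20 °C; cold aqueous wash, used crude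
Reagents that add atoms: methanesulfonyl chloride, CS(=O)(=O)Cl
Why: O-Sulfonylation of the oxime at low temperature turns N–OH into a leaving group without E/Z isomerisation or premature rearrangement.

**Step 7**
Reactants: 10 11-bromoundec-1-ene; 11 (S)-2-methyloxirane
Product: 13 (2S)-tetradec-13-en-2-ol, via Grignard reagent 12 (not isolated)
Conditions: Mg, THF; CuI (10 mol %), 11, −30 → 0 °C; aqueous work-up
Reagents that add atoms: none
Why: Copper-catalysed Grignard opening of a terminal epoxide (SN2 at the CH2 terminus), so that the stereocentre of (S)-propylene oxide is carried unchanged into C15′.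

**Step 8**
Reactants: 13 (2S)-tetradec-13-en-2-ol
Product: 14 ({[(2S)-tetradec-13-en-2-yl]oxy}methyl)benzene
Conditions: NaH, BnBr, TBAI (cat.), THF, 0 °C → rt
Reagents that add atoms: benzyl bromide, BrCc1ccccc1
Why: Williamson ether synthesis that masks the C15′ hydroxyl before the epoxide and alane chemistry without touching the C–O bond of the stereocentre.

**Step 9**
Reactants: 14 ({[(2S)-tetradec-13-en-2-yl]oxy}methyl)benzene
Product: 15 2-[(11S)-11-(benzyloxy)dodecyl]oxirane (both epimers at the oxirane carbon)
Conditions: mCPBA, NaHCO3, CH2Cl2, 0 °C → rt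
Reagents that add atoms: mCPBA, OOC(=O)c1cccc(Cl)c1
Why: Prilezhaev epoxidation of the terminal alkene; the remote stereocentre exerts no control, so that both oxirane epimers form and are sorted in step 10.

**Step 10**
Reactants: 15 2-[(11S)-11-(benzyloxy)dodecyl]oxirane (epimer mixture)
Product: 16 (2S)-2-[(11S)-11-(benzyloxy)dodecyl]oxirane
Conditions: (S,S)-(salen)Co (0.5 mol %), AcOH, air; H2O (0.55 equiv), THF, 0 °C → rt
Reagents that add atoms: none
Why: Jacobsen hydrolytic kinetic resolution: the (S,S)-(salen)Co(III) catalyst hydrolyses the (R)-configured oxirane epimer selectively by cooperative bimetallic activation and should leave the (S)-oxirane (later C4′), which is separated from the polar diol by chromatography.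

**Step 11**
Reactants: 16 (2S)-2-[(11S)-11-(benzyloxy)dodecyl]oxirane
Product: 17 (4S,15S)-15-(benzyloxy)hexadec-1-yn-4-ol
Conditions: lithium acetylide·ethylenediamine, DMSO, rt; aqueous work-up
Reagents that add atoms: lithium acetylide–ethylenediamine complex, [Li]C#C.NCCN
Why: SN2 opening of the terminal epoxide by acetylide at the unsubstituted carbon, which leaves the C4′–O bond and its configuration untouched and installs C1′ and C2′.

**Step 12**
Reactants: 17 (4S,15S)-15-(benzyloxy)hexadec-1-yn-4-ol
Product: 18 (4S,15S)-4,15-bis(benzyloxy)hexadec-1-yne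
Conditions: NaH, BnBr, TBAI (cat.), THF, 0 °C → rt
Reagents that add atoms: benzyl bromide, BrCc1ccccc1
Why: Williamson ether synthesis; the alkoxide is formed and alkylated far faster than the much less acidic terminal alkyne C–H reacts, so that the alkyne stays free for metalation.

**Step 13**
Reactants: 18 (4S,15S)-4,15-bis(benzyloxy)hexadec-1-yne; 9 (1E,2S,3S)-3-(benzyloxy)-2-methylcyclopentan-1-one O-(methylsulfonyl)oxime
Product: 22 (2R,3S,6R)-3-(benzyloxy)-6-[(4S,15S)-4,15-bis(benzyloxy)hexadec-1-yn-1-yl]-2-methylpiperidine, via lithium acetylide 19 (not isolated), via diethyl(alkynyl)alane 20 (not isolated), via alkynyl ketimine 21 (not isolated)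
Conditions: 18 (1.5 equiv), n-BuLi, toluene, 0 °C; Et2AlCl, 0 °C → rt; 9, CH2Cl2, −78 → 0 °C; DIBAL-H, −78 → 0 °C; aq. Rochelle salt (excess 18 recovered)
Reagents that add atoms: none
Why: The Lewis-acidic alane ionises the N–OMs bond of (E)-9 while the antiperiplanar C2–C6 bond shifts from carbon to nitrogen with retention at C2, so that a ring C–C bond is cleaved, N1 is inserted and an electrophilic nitrilium/imidoyl carbon (C6) arises, which is captured at once by the alkynyl ligand of 20 to forge C6–C1′ and give ketimine 21. The closest known reaction type is the organoaluminium-promoted Beckmann rearrangement–alkylation of cycloalkanone oxime sulfonates with in situ DIBAL-H reduction, which turns cyclopentanone oxime sulfonates into 2-substituted piperidines. The piperidine ring is not closed by a cyclisation but arises by one-atom ring expansion (5 → 6) through the 1,2-shift. The only new stereocentre, C6, is set in the hydride step: DIBAL-H should attack the half-chair of 21, in which 2-CH3 and 3-OBn are pseudo-equatorial, along the axial trajectory, which places the slim alkynyl group equatorial and cis to the 2-methyl group. Three selectivities are needed: migration of C2 rather than C5, secured by the E geometry of the oxime and the higher migratory aptitude of the secondary carbon; transfer of alkynyl rather than ethyl, secured by the much greater transfer aptitude of sp-carbon ligands on aluminium; and rearrangement rather than fragmentation, secured by the inductively destabilising 3-OBn group next to the migrating carbon, which disfavours a free cation at C2.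

**Step 14**
Reactants: 22 (2R,3S,6R)-3-(benzyloxy)-6-[(4S,15S)-4,15-bis(benzyloxy)hexadec-1-yn-1-yl]-2-methylpiperidine
Product: 23 (2R,3S,6S)-6-[(4S,15S)-4,15-dihydroxyhexadecyl]-2-methylpiperidin-3-ol
Conditions: H2 (1 → 4 bar), Pd(OH)2/C, MeOH, then AcOH as co-solvent, rt; aq. K2CO3 work-up
Reagents that add atoms: none
Why: Heterogeneous catalytic hydrogenation saturates the alkyne first and, after acidification to keep the amine protonated, hydrogenolyses the three benzyl ethers; no stereocentre is touched (the C6 descriptor changes from R to S only through CIP ranking).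

**Compound list**
1 | 2-methylcyclopent-2-en-1-one | CC1=CCCC1=O | starting material
2 | (1S)-2-methylcyclopent-2-en-1-ol | O[C@H]1CCC=C1C | intermediate
3 | ({[(1S)-2-methylcyclopent-2-en-1-yl]oxy}methyl)benzene | C(O[C@H]1CCC=C1C)c1ccccc1 | intermediate
4 | 9-[(1S,2R,3S)-3-(benzyloxy)-2-methylcyclopentyl]-9-borabicyclo[3.3.1]nonane | C1CC2CCCC(C1)B2[C@H]1CC[C@H](OCc3ccccc3)[C@@H]1C | intermediate
5 | (1S,2R,3S)-3-(benzyloxy)-2-methylcyclopentan-1-ol | O[C@H]1CC[C@H](OCc2ccccc2)[C@@H]1C | intermediate
6 | (2S,3S)-3-(benzyloxy)-2-methylcyclopentan-1-one (cis) | O=C1CC[C@H](OCc2ccccc2)[C@@H]1C | intermediate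
7 | (2R,3S)-3-(benzyloxy)-2-methylcyclopentan-1-one (trans) | O=C1CC[C@H](OCc2ccccc2)[C@H]1C | intermediate
8 | (1E,2S,3S)-3-(benzyloxy)-2-methylcyclopentan-1-one oxime | O/N=C1\CC[C@H](OCc2ccccc2)[C@H]1C | intermediate
9 | (1E,2S,3S)-3-(benzyloxy)-2-methylcyclopentan-1-one O-(methylsulfonyl)oxime | CS(=O)(=O)O/N=C1\CC[C@H](OCc2ccccc2)[C@H]1C | intermediate
10 | 11-bromoundec-1-ene | C=CCCCCCCCCCBr | starting material
11 | (S)-2-methyloxirane | C[C@H]1CO1 | starting material
12 | undec-10-en-1-ylmagnesium bromide | C=CCCCCCCCCC[Mg]Br | intermediate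
13 | (2S)-tetradec-13-en-2-ol | C[C@H](O)CCCCCCCCCCC=C | intermediate
14 | ({[(2S)-tetradec-13-en-2-yl]oxy}methyl)benzene | C[C@H](OCc1ccccc1)CCCCCCCCCCC=C | intermediate
15 | 2-[(11S)-11-(benzyloxy)dodecyl]oxirane, both oxirane epimers | C[C@H](OCc1ccccc1)CCCCCCCCCCC1CO1 | intermediate
16 | (2S)-2-[(11S)-11-(benzyloxy)dodecyl]oxirane | C[C@H](OCc1ccccc1)CCCCCCCCCC[C@H]1CO1 | intermediate
17 | (4S,15S)-15-(benzyloxy)hexadec-1-yn-4-ol | C[C@H](OCc1ccccc1)CCCCCCCCCC[C@H](O)CC#C | intermediate
18 | (4S,15S)-4,15-bis(benzyloxy)hexadec-1-yne | C[C@H](OCc1ccccc1)CCCCCCCCCC[C@H](OCc1ccccc1)CC#C | intermediate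
19 | [(4S,15S)-4,15-bis(benzyloxy)hexadec-1-yn-1-yl]lithium | C[C@H](OCc1ccccc1)CCCCCCCCCC[C@H](OCc1ccccc1)CC#C[Li] | intermediate
20 | [(4S,15S)-4,15-bis(benzyloxy)hexadec-1-yn-1-yl]diethylaluminium | C[C@H](OCc1ccccc1)CCCCCCCCCC[C@H](OCc1ccccc1)CC#C[Al](CC)CC | intermediate
21 | (2R,3S)-3-(benzyloxy)-6-[(4S,15S)-4,15-bis(benzyloxy)hexadec-1-yn-1-yl]-2-methyl-2,3,4,5-tetrahydropyridine | C[C@H](OCc1ccccc1)CCCCCCCCCC[C@H](OCc1ccccc1)CC#CC1=N[C@H](C)[C@@H](OCc2ccccc2)CC1 | intermediate
22 | (2R,3S,6R)-3-(benzyloxy)-6-[(4S,15S)-4,15-bis(benzyloxy)hexadec-1-yn-1-yl]-2-methylpiperidine | C[C@H](OCc1ccccc1)CCCCCCCCCC[C@H](OCc1ccccc1)CC#C[C@H]1CC[C@H](OCc2ccccc2)[C@@H](C)N1 | intermediate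
23 | (2R,3S,6S)-6-[(4S,15S)-4,15-dihydroxyhexadecyl]-2-methylpiperidin-3-ol | C[C@H](O)CCCCCCCCCC[C@H](O)CCC[C@H]1CC[C@H](O)[C@@H](C)N1 | target

**Total step count:** 14. **Longest linear sequence:** 8 steps (steps 1–6, 13, 14; the chain branch, steps 7–12, 13, 14, is equally long).

**Steps most likely to fail**

**Step 13.**
- An ethyl ligand may be transferred in competition, or the electrophilic C6 may be captured by mesylate or chloride.
- The oxime sulfonate may partly isomerise from E to Z, so that C5 migrates instead of C2.
- The three benzyl ether donors may weaken the Lewis acidity of the alane.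
- Hydride delivery to the aluminium-complexed imine may show poor facial selectivity.

The fallback separates rearrangement and C–C bond formation, and it sets out from 9 and 18. Solvolysis of 9 in aqueous dioxane with NaHCO3 gives the Beckmann lactam (5S,6R)-5-(benzyloxy)-6-methylpiperidin-2-one F1. Boc2O/DMAP converts it into the activated N-Boc lactam F2. Lithium acetylide 19 (from 18, n-BuLi, THF, −78 °C) adds to the lactam carbonyl, and the ring opens to the N-Boc amino ynone F3. TFA removes the carbamate, and the free amine condenses with the ketone to imine 21, now free of aluminium. NaBH4 in MeOH reduces 21 by axial attack, and the route is rejoined at 22.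

**Step 4.**
- Benzyl alcohol may be lost by E1cB elimination from the same enolate that mediates the epimerisation.
- The equilibration may remain incomplete.

The fallback sets the trans relationship kinetically, by the syn addition of hydroboration, and it sets out from 2. TBSCl/imidazole gives the silyl ether F4. 9-BBN adds anti to OTBS to give the B-alkyl-9-BBN F5. NaOH/H2O2 turns it into the alcohol F6, whose new hydroxyl is trans to the methyl group. NaH/BnBr gives the benzyl ether F7, and TBAF liberates the former CBS carbinol in the alcohol F8. TPAP/NMO oxidises F8 directly to the trans-ketone without any base treatment, so the route is rejoined at 7. A rotation about the axis through C2 shows that the same enantiomer results.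

**Step 14.**
- The basic amine may poison the palladium, so that O-debenzylation stalls.
- The propargylic/allylic C6–N bond may be hydrogenolysed before the π-system is saturated.

The fallback masks the nitrogen first and sets out from 22. Boc2O (neat, warm) gives the carbamate F9. H2 over Pd/C in EtOAc/MeOH saturates the alkyne and removes the benzyl groups to give the N-Boc triol F10. HCl in MeOH then removes the carbamate, and the route is rejoined at 23.

**Further compounds**
F1 | step 13 | (5S,6R)-5-(benzyloxy)-6-methylpiperidin-2-one | O=C1CC[C@H](OCc2ccccc2)[C@@H](C)N1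
F2 | step 13 | tert-butyl (2R,3S)-3-(benzyloxy)-2-methyl-6-oxopiperidine-1-carboxylate | O=C1CC[C@H](OCc2ccccc2)[C@@H](C)N1C(=O)OC(C)(C)C
F3 | step 13 | tert-butyl [(2R,3S,10S,21S)-3,10,21-tris(benzyloxy)-6-oxodocos-7-yn-2-yl]carbamate | C[C@H](OCc1ccccc1)CCCCCCCCCC[C@H](OCc1ccccc1)CC#CC(=O)CC[C@H](OCc1ccccc1)[C@@H](C)NC(=O)OC(C)(C)C
F4 | step 4 | tert-butyldimethyl{[(1S)-2-methylcyclopent-2-en-1-yl]oxy}silane | CC(C)(C)[Si](C)(C)O[C@H]1CCC=C1C
F5 | step 4 | 9-{(1S,2R,3S)-3-[(tert-butyldimethylsilyl)oxy]-2-methylcyclopentyl}-9-borabicyclo[3.3.1]nonane | C1CC2CCCC(C1)B2[C@H]1CC[C@H](O[Si](C)(C)C(C)(C)C)[C@@H]1C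
F6 | step 4 | (1S,2R,3S)-3-[(tert-butyldimethylsilyl)oxy]-2-methylcyclopentan-1-ol | O[C@H]1CC[C@H](O[Si](C)(C)C(C)(C)C)[C@@H]1C
F7 | step 4 | {[(1S,2R,3S)-3-(benzyloxy)-2-methylcyclopentyl]oxy}(tert-butyl)dimethylsilane | C(O[C@H]1CC[C@H](O[Si](C)(C)C(C)(C)C)[C@@H]1C)c1ccccc1
F8 | step 4 | (1S,2S,3S)-3-(benzyloxy)-2-methylcyclopentan-1-ol | C(O[C@H]1CC[C@H](O)[C@@H]1C)c1ccccc1
F9 | step 14 | tert-butyl (2R,3S,6R)-3-(benzyloxy)-6-[(4S,15S)-4,15-bis(benzyloxy)hexadec-1-yn-1-yl]-2-methylpiperidine-1-carboxylate | C[C@H](OCc1ccccc1)CCCCCCCCCC[C@H](OCc1ccccc1)CC#C[C@H]1CC[C@H](OCc2ccccc2)[C@@H](C)N1C(=O)OC(C)(C)C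
F10 | step 14 | tert-butyl (2R,3S,6S)-6-[(4S,15S)-4,15-dihydroxyhexadecyl]-3-hydroxy-2-methylpiperidine-1-carboxylate | C[C@H](O)CCCCCCCCCC[C@H](O)CCC[C@H]1CC[C@H](O)[C@@H](C)N1C(=O)OC(C)(C)C
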